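**Retrosynthetic overview**

- Pestallic acid P ⇐ its ethyl ester ⇐ hydroxyl-directed reduction of a ring ketone ⇐ α′-allylation of a cross-conjugated enone with ethyl (E)-4-bromo-2-methylbut-2-enoate ⇐ Suzuki coupling of an α-bromoenone with (E)-hept-1-enylboronic acid.
- The enone ⇐ Saegusa–Ito oxidation of a silyl enol ether ⇐ Diels–Alder adduct of the 2-silyloxy diene CH2=C(OTBS)–CH=CH–CH2OTBS and vinylene carbonate. This cycloaddition makes the bond from the CH2OH-bearing ring carbon to its carbinol neighbour and the bond from the other diol carbon to the side-chain-bearing carbon.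
- Enabling feature: in the cyclohexene the lone carbinol carbon sits between the side-chain carbon and the tetrasubstituted C=C (a reduced enone), so these four ring carbons are a 2-oxy-1,3-diene. The cis-diol pair on the opposite edge of the ring is a cis-enediol, i.e. vinylene carbonate.
- Ring order: the carbocycle, cis-fused to the dioxolanone, forms in the cycloaddition (the only ring-forming C–C step). The five-membered carbonate is then exchanged for an acetonide, a temporary ring that shields one face during the allylation.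

Key step: step 3

Remark on the chemistry: both cycloaddition partners are achiral, so the cycloadduct and the diol made from it are racemates (drawn as the enantiomer that is carried on). The absolute configuration is secured by an enzymatic kinetic resolution in step 5, which costs half of the material at that point.

**Route**

Step 1
Reactants: 1 (tert-butyldimethylsilyloxy)acetaldehyde; 2 1-(triphenylphosphoranylidene)propan-2-one
Product: 3 (3E)-5-[(tert-butyldimethylsilyl)oxy]pent-3-en-2-one
Conditions: CH2Cl2, rt to 40 °C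
Reagents that add atoms: none
Why: Wittig olefination with a stabilised acyl ylide should give the E-enone selectively; no stereocentre is formed.

Step 2
Reactants: 3 (3E)-5-[(tert-butyldimethylsilyl)oxy]pent-3-en-2-one
Product: 4 (3E)-2,5-bis[(tert-butyldimethylsilyl)oxy]penta-1,3-diene
Conditions: TBSOTf, Et3N, Et2O, 0 °C
Reagents that add atoms: tert-butyldimethylsilyl trifluoromethanesulfonate, CC(C)(C)[Si](C)(C)OS(=O)(=O)C(F)(F)F
Why: Soft enolisation of the methyl ketone (silyl triflate/amine, kinetic deprotonation of the methyl group) should give the cross-conjugated 2-silyloxy diene and leave the E-alkene untouched.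

Step 3
Reactants: 4 (3E)-2,5-bis[(tert-butyldimethylsilyl)oxy]penta-1,3-diene; 5 vinylene carbonate (1,3-dioxol-2-one)
Product: 6 rac-(3aR,4S,7aS)-6-[(tert-butyldimethylsilyl)oxy]-4-{[(tert-butyldimethylsilyl)oxy]methyl}-3a,4,7,7a-tetrahydro-1,3-benzodioxol-2-one (cis-fused carbonate; CH2OTBS expected cis to both ring oxygens)
Conditions: 5 (3 equiv), toluene, BHT (cat.), sealed tube, 170 °C
Reagents that add atoms: none
Why: A concerted, thermally allowed suprafacial [4+2] cycloaddition (Diels–Alder) joins the two termini of the 2-silyloxy diene to the two olefinic carbons of vinylene carbonate, so both new ring bonds form in one event. The closest known reaction type is the thermal Diels–Alder reaction of 2-silyloxy-1,3-dienes with electron-poor alkenes and of vinylene carbonate with oxygenated dienes, as used for cyclitols. The cyclohexene ring is closed by the intermolecular cycloaddition itself (4π + 2π, both σ-bonds on one face of each partner), and the dioxolanone ring is carried in intact and ends cis-fused. The two carbinol stereocentres are cis because addition to the Z-locked cyclic dienophile is stereospecific; the third stereocentre (CH2OTBS carbon, expected endo) is erased in step 7 and needs no control. Regiochemistry is no issue because the dienophile is symmetric, and the mechanism fixes the new silyl enol ether double bond between the oxygenated carbon and the unsubstituted carbon, which later places the enone correctly. The step needs only that the cross-conjugated diene reacts through its s-cis conformer, which the E-geometry (CH2OTBS outside) and the unsubstituted CH2 terminus secure.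

Step 4
Reactants: 6 rac-(3aR,4S,7aS)-6-[(tert-butyldimethylsilyl)oxy]-4-{[(tert-butyldimethylsilyl)oxy]methyl}-3a,4,7,7a-tetrahydro-1,3-benzodioxol-2-one
Product: 7 rac-(1S,2R,3S)-5-[(tert-butyldimethylsilyl)oxy]-3-{[(tert-butyldimethylsilyl)oxy]methyl}cyclohex-4-ene-1,2-diol (all-cis)
Conditions: LiAlH4, Et2O, 0 °C; Na2SO4·10H2O quench
Reagents that add atoms: none
Why: Hydride reduction of the cyclic carbonate gives the diol and methanol while the silyl enol ether and silyl ether are inert, and removing the carbonate before the ketone is unveiled avoids a β-acyloxy ketone that would eliminate; stereocentres are untouched.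

Step 5
Reactants: 7 rac-(1S,2R,3S)-5-[(tert-butyldimethylsilyl)oxy]-3-{[(tert-butyldimethylsilyl)oxy]methyl}cyclohex-4-ene-1,2-diol
Product: 8 (1S,2R,3S)-5-[(tert-butyldimethylsilyl)oxy]-3-{[(tert-butyldimethylsilyl)oxy]methyl}cyclohex-4-ene-1,2-diol (single enantiomer, recovered unreacted)
Conditions: immobilised Burkholderia cepacia lipase (Amano PS), vinyl acetate, MTBE, 30 °C, stopped just past half conversion
Reagents that add atoms: none
Why: Lipase-catalysed transesterification (enzymatic kinetic resolution of a secondary alcohol) should acetylate the less hindered hydroxyl of the (1R,2S,3R) enantiomer faster, following the usual preference of these lipases for the R-configured carbinol, so the (1S,2R,3S) diol is recovered with high enantiomeric purity once conversion passes one half.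

Step 6
Reactants: 8 (1S,2R,3S)-5-[(tert-butyldimethylsilyl)oxy]-3-{[(tert-butyldimethylsilyl)oxy]methyl}cyclohex-4-ene-1,2-diol
Product: 9 (3aR,4S,7aS)-6-[(tert-butyldimethylsilyl)oxy]-4-{[(tert-butyldimethylsilyl)oxy]methyl}-2,2-dimethyl-3a,4,7,7a-tetrahydro-1,3-benzodioxole (acetonide of 8)
Conditions: 2-methoxypropene, PPTS (cat.), CH2Cl2, 0 °C; Et3N quench
Reagents that add atoms: 2-methoxypropene, COC(C)=C
Why: Acid-catalysed acetalisation of the cis-1,2-diol with the far more basic alkyl enol ether is fast at 0 °C and should leave the TBS enol ether intact; no stereocentre changes.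

Step 7
Reactants: 9 (3aR,4S,7aS)-6-[(tert-butyldimethylsilyl)oxy]-4-{[(tert-butyldimethylsilyl)oxy]methyl}-2,2-dimethyl-3a,4,7,7a-tetrahydro-1,3-benzodioxole
Product: 10 (4R,5S)-3-{[(tert-butyldimethylsilyl)oxy]methyl}-4,5-(isopropylidenedioxy)cyclohex-2-en-1-one
Conditions: Pd(OAc)2 (1.1 equiv), MeCN, rt
Reagents that add atoms: none
Why: Saegusa–Ito oxidation: the silyl enol ether gives a divalent palladium enolate whose β-hydride elimination can only take the hydrogen of the CH(CH2OTBS) carbon, so the enone forms regiospecifically and that stereocentre is erased.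

Step 8
Reactants: 10 (4R,5S)-3-{[(tert-butyldimethylsilyl)oxy]methyl}-4,5-(isopropylidenedioxy)cyclohex-2-en-1-one
Product: 12 (4R,5S)-2-bromo-3-{[(tert-butyldimethylsilyl)oxy]methyl}-4,5-(isopropylidenedioxy)cyclohex-2-en-1-one, via dibromide 11 (not isolated)
Conditions: Br2, CH2Cl2, −20 °C; then Et3N, 0 °C
Reagents that add atoms: bromine, BrBr
Why: Bromine addition to the enone C=C followed by amine-induced loss of HBr through the enolate (addition–elimination α-bromination) works on β-substituted enones, where amine-catalysed iodination is sluggish.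

Step 9
Reactants: 12 (4R,5S)-2-bromo-3-{[(tert-butyldimethylsilyl)oxy]methyl}-4,5-(isopropylidenedioxy)cyclohex-2-en-1-one; 13 (E)-hept-1-en-1-ylboronic acid
Product: 14 (4R,5S)-2-[(1E)-hept-1-en-1-yl]-3-{[(tert-butyldimethylsilyl)oxy]methyl}-4,5-(isopropylidenedioxy)cyclohex-2-en-1-one
Conditions: PdCl2(PhCN)2 (cat.), AsPh3, Ag2O, THF/H2O, rt
Reagents that add atoms: none
Why: Suzuki–Miyaura coupling of an α-bromoenone with an alkenylboronic acid (zerovalent palladium cycle, silver oxide as a mild activator for the base-sensitive enone) proceeds with retention of the E-geometry.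

Step 10
Reactants: 15 glycolaldehyde dimer (1,4-dioxane-2,5-diol); 16 ethyl 2-(triphenylphosphoranylidene)propanoate
Product: 17 ethyl (2E)-4-hydroxy-2-methylbut-2-enoate
Conditions: THF, 65 °C
Reagents that add atoms: none
Why: Wittig olefination of the monomeric aldehyde, released from the dimer on heating, with a stabilised α-methyl ylide should give the E-trisubstituted enoate.

Step 11
Reactants: 17 ethyl (2E)-4-hydroxy-2-methylbut-2-enoate
Product: 18 ethyl (2E)-4-bromo-2-methylbut-2-enoate
Conditions: CBr4, PPh3, CH2Cl2, 0 °C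
Reagents that add atoms: carbon tetrabromide, BrC(Br)(Br)Br
Why: Appel bromination of the primary allylic alcohol (SN2 at carbon) leaves the alkene geometry untouched.

Step 12
Reactants: 14 (4R,5S)-2-[(1E)-hept-1-en-1-yl]-3-{[(tert-butyldimethylsilyl)oxy]methyl}-4,5-(isopropylidenedioxy)cyclohex-2-en-1-one; 18 ethyl (2E)-4-bromo-2-methylbut-2-enoate
Product: 20 (4R,5S,6S)-6-[(2E)-4-ethoxy-3-methyl-4-oxobut-2-en-1-yl]-2-[(1E)-hept-1-en-1-yl]-3-{[(tert-butyldimethylsilyl)oxy]methyl}-4,5-(isopropylidenedioxy)cyclohex-2-en-1-one, via lithium enolate 19 (not isolated)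
Conditions: LiN(SiMe3)2, THF, −78 °C; then 18, DMPU, −78 to −40 °C
Reagents that add atoms: none
Why: Kinetic α′-deprotonation gives the cross-conjugated lithium enolate, which should be alkylated (SN2) by the allylic bromide on the face opposite the cis-fused acetonide, setting the side-chain stereocentre trans to the neighbouring oxygen; the low temperature is meant to suppress β-elimination of that oxygen.

Step 13
Reactants: 20 (4R,5S,6S)-6-[(2E)-4-ethoxy-3-methyl-4-oxobut-2-en-1-yl]-2-[(1E)-hept-1-en-1-yl]-3-{[(tert-butyldimethylsilyl)oxy]methyl}-4,5-(isopropylidenedioxy)cyclohex-2-en-1-one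
Product: 21 (4R,5S,6S)-6-[(2E)-4-ethoxy-3-methyl-4-oxobut-2-en-1-yl]-2-[(1E)-hept-1-en-1-yl]-4,5-dihydroxy-3-(hydroxymethyl)cyclohex-2-en-1-one
Conditions: AcOH/THF/H2O (3:1:1), 40 °C
Reagents that add atoms: none
Why: Mild aqueous acid hydrolyses the acetonide and the primary silyl ether (acetal hydrolysis and protodesilylation) at the ketone stage, before an acid-labile dienyl carbinol exists, as in acetonide removal from related β-hydroxy cyclohexenones.

Step 14
Reactants: 21 (4R,5S,6S)-6-[(2E)-4-ethoxy-3-methyl-4-oxobut-2-en-1-yl]-2-[(1E)-hept-1-en-1-yl]-4,5-dihydroxy-3-(hydroxymethyl)cyclohex-2-en-1-one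
Product: 22 ethyl (2E)-4-[(1R,2S,5R,6S)-3-[(1E)-hept-1-en-1-yl]-2,5,6-trihydroxy-4-(hydroxymethyl)cyclohex-3-en-1-yl]-2-methylbut-2-enoate
Conditions: Me4NBH(OAc)3, MeCN/AcOH (1:1), −30 to −20 °C
Reagents that add atoms: none
Why: Hydroxyl-directed Evans–Saksena reduction: the hydroxyl β to the ketone binds boron and delivers hydride on its own face, so the new carbinol should be 1,3-anti to it and cis to the side chain, which is also the face an external hydride prefers (anti to the α′-substituent).

Step 15
Reactants: 22 ethyl (2E)-4-[(1R,2S,5R,6S)-3-[(1E)-hept-1-en-1-yl]-2,5,6-trihydroxy-4-(hydroxymethyl)cyclohex-3-en-1-yl]-2-methylbut-2-enoate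
Product: 24 pestallic acid P, via lithium carboxylate 23 (not isolated)
Conditions: LiOH, THF/H2O, 0 °C to rt; then 1 M HCl to pH 3
Reagents that add atoms: lithium hydroxide, [Li+].[OH-]
Why: Saponification of the ethyl ester followed by careful acidification; no ketone is left, so retro-aldol and elimination pathways are closed and the E-enoate and allylic alcohols should survive.

**Compound list**

1 | (tert-butyldimethylsilyloxy)acetaldehyde | O=CCO[Si](C)(C)C(C)(C)C | starting material
2 | 1-(triphenylphosphoranylidene)propan-2-one | CC(=O)C=P(c1ccccc1)(c1ccccc1)c1ccccc1 | starting material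
3 | (3E)-5-[(tert-butyldimethylsilyl)oxy]pent-3-en-2-one | CC(=O)/C=C/CO[Si](C)(C)C(C)(C)C | intermediate
4 | (3E)-2,5-bis[(tert-butyldimethylsilyl)oxy]penta-1,3-diene | C=C(O[Si](C)(C)C(C)(C)C)/C=C/CO[Si](C)(C)C(C)(C)C | intermediate
5 | vinylene carbonate (1,3-dioxol-2-one) | O=C1OC=CO1 | starting material
6 | rac-(3aR,4S,7aS)-6-[(tert-butyldimethylsilyl)oxy]-4-{[(tert-butyldimethylsilyl)oxy]methyl}-3a,4,7,7a-tetrahydro-1,3-benzodioxol-2-one (racemate, drawn as the enantiomer carried on) | C1=C(O[Si](C)(C)C(C)(C)C)C[C@@H]2OC(=O)O[C@@H]2[C@@H]1CO[Si](C)(C)C(C)(C)C | intermediate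
7 | rac-(1S,2R,3S)-5-[(tert-butyldimethylsilyl)oxy]-3-{[(tert-butyldimethylsilyl)oxy]methyl}cyclohex-4-ene-1,2-diol (racemate, drawn as the enantiomer carried on) | C1=C(O[Si](C)(C)C(C)(C)C)C[C@H](O)[C@H](O)[C@@H]1CO[Si](C)(C)C(C)(C)C | intermediate
8 | (1S,2R,3S)-5-[(tert-butyldimethylsilyl)oxy]-3-{[(tert-butyldimethylsilyl)oxy]methyl}cyclohex-4-ene-1,2-diol (single enantiomer) | C1=C(O[Si](C)(C)C(C)(C)C)C[C@H](O)[C@H](O)[C@@H]1CO[Si](C)(C)C(C)(C)C | intermediate
9 | (3aR,4S,7aS)-6-[(tert-butyldimethylsilyl)oxy]-4-{[(tert-butyldimethylsilyl)oxy]methyl}-2,2-dimethyl-3a,4,7,7a-tetrahydro-1,3-benzodioxole | C1=C(O[Si](C)(C)C(C)(C)C)C[C@@H]2OC(C)(C)O[C@@H]2[C@@H]1CO[Si](C)(C)C(C)(C)C | intermediate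
10 | (4R,5S)-3-{[(tert-butyldimethylsilyl)oxy]methyl}-4,5-(isopropylidenedioxy)cyclohex-2-en-1-one | O=C1C=C(CO[Si](C)(C)C(C)(C)C)[C@H]2OC(C)(C)O[C@H]2C1 | intermediate
11 | (4S,5S)-2,3-dibromo-3-{[(tert-butyldimethylsilyl)oxy]methyl}-4,5-(isopropylidenedioxy)cyclohexan-1-one (mixture at the two C–Br carbons) | O=C1C(Br)C(Br)(CO[Si](C)(C)C(C)(C)C)[C@H]2OC(C)(C)O[C@H]2C1 | intermediate
12 | (4R,5S)-2-bromo-3-{[(tert-butyldimethylsilyl)oxy]methyl}-4,5-(isopropylidenedioxy)cyclohex-2-en-1-one | O=C1C(Br)=C(CO[Si](C)(C)C(C)(C)C)[C@H]2OC(C)(C)O[C@H]2C1 | intermediate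
13 | (E)-hept-1-en-1-ylboronic acid | CCCCC/C=C/B(O)O | starting material
14 | (4R,5S)-2-[(1E)-hept-1-en-1-yl]-3-{[(tert-butyldimethylsilyl)oxy]methyl}-4,5-(isopropylidenedioxy)cyclohex-2-en-1-one | O=C1C(/C=C/CCCCC)=C(CO[Si](C)(C)C(C)(C)C)[C@H]2OC(C)(C)O[C@H]2C1 | intermediate
15 | glycolaldehyde dimer (1,4-dioxane-2,5-diol) | OC1COC(O)CO1 | starting material
16 | ethyl 2-(triphenylphosphoranylidene)propanoate | CCOC(=O)C(C)=P(c1ccccc1)(c1ccccc1)c1ccccc1 | starting material
17 | ethyl (2E)-4-hydroxy-2-methylbut-2-enoate | CCOC(=O)/C(C)=C/CO | intermediate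
18 | ethyl (2E)-4-bromo-2-methylbut-2-enoate | CCOC(=O)/C(C)=C/CBr | intermediate
19 | lithium cross-conjugated dienolate of 14 | [Li]OC1=C[C@@H]2OC(C)(C)O[C@@H]2C(CO[Si](C)(C)C(C)(C)C)=C1/C=C/CCCCC | intermediate
20 | (4R,5S,6S)-6-[(2E)-4-ethoxy-3-methyl-4-oxobut-2-en-1-yl]-2-[(1E)-hept-1-en-1-yl]-3-{[(tert-butyldimethylsilyl)oxy]methyl}-4,5-(isopropylidenedioxy)cyclohex-2-en-1-one | O=C1C(/C=C/CCCCC)=C(CO[Si](C)(C)C(C)(C)C)[C@H]2OC(C)(C)O[C@H]2[C@@H]1C/C=C(\C)C(=O)OCC | intermediate
21 | (4R,5S,6S)-6-[(2E)-4-ethoxy-3-methyl-4-oxobut-2-en-1-yl]-2-[(1E)-hept-1-en-1-yl]-4,5-dihydroxy-3-(hydroxymethyl)cyclohex-2-en-1-one | O=C1C(/C=C/CCCCC)=C(CO)[C@@H](O)[C@@H](O)[C@@H]1C/C=C(\C)C(=O)OCC | intermediate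
22 | ethyl (2E)-4-[(1R,2S,5R,6S)-3-[(1E)-hept-1-en-1-yl]-2,5,6-trihydroxy-4-(hydroxymethyl)cyclohex-3-en-1-yl]-2-methylbut-2-enoate | O[C@@H]1C(/C=C/CCCCC)=C(CO)[C@@H](O)[C@@H](O)[C@@H]1C/C=C(\C)C(=O)OCC | intermediate
23 | lithium carboxylate of pestallic acid P | O[C@@H]1C(/C=C/CCCCC)=C(CO)[C@@H](O)[C@@H](O)[C@@H]1C/C=C(\C)C(=O)[O-].[Li+] | intermediate
24 | pestallic acid P, (2E)-4-[(1R,2S,5R,6S)-3-[(1E)-hept-1-en-1-yl]-2,5,6-trihydroxy-4-(hydroxymethyl)cyclohex-3-en-1-yl]-2-methylbut-2-enoic acid | CCCCC/C=C/C1=C(CO)[C@@H](O)[C@@H](O)[C@H](C/C=C(\C)C(=O)O)[C@@H]1O | target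

**Step count and risks**

Total steps: 15. Longest linear sequence: 13 steps (steps 1–9 and 12–15); steps 10–11 are a two-step side branch.

Steps most likely to fail:

Step 12. The lithium enolate may expel the acetonide oxygen on the neighbouring carbon (β-elimination, then aromatisation), or it may add to the enoate of the bromide instead of displacing bromide. The fallback makes the same C–C bond under neutral conditions by a Tsuji–Trost allylation and sets out from 14. Deprotonation of 14 with LiN(SiMe3)2 in the presence of Me3SiCl (internal quench, −78 °C) should give the trimethylsilyl dienol ether of 14 F1, so that the free enolate lives only briefly. Alcohol 17 is converted with methyl chloroformate and pyridine into ethyl (2E)-4-[(methoxycarbonyl)oxy]-2-methylbut-2-enoate F2. Pd2(dba)3 with dppe in THF should then ionise the carbonate to the π-allyl complex and join it at its unsubstituted terminus to the α′-carbon, again on the face away from the acetonide, which rejoins the route at 20.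

Step 3. The cycloaddition may be too slow at a temperature the silyl enol ether tolerates, so that desilylation or polymerisation of the partners wins. The fallback sets out from 4 and uses a dienophile of the same kind carrying two activating chlorine atoms, 4,5-dichloro-1,3-dioxol-2-one, which is far more electron-poor and should add at about 110 °C to give the dichloro cycloadduct F3. Radical dechlorination with Bu3SnH and AIBN in benzene at 80 °C then removes both chlorines; hydrogen transfer to the two ring-fusion radicals can only give the cis-fused carbonate, so the route is rejoined at 6.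

Step 5. The lipase may discriminate poorly between the enantiomers, or acylate both hydroxyls, so that the recovered diol is not enantiopure at useful recovery. The fallback replaces enzymatic discrimination by physical separation and sets out from 7. Racemic 7 is taken through the conditions of steps 6 and 7 to the racemic acetonide silyl enol ether F4 and then to the racemic enone acetonide F5. The enantiomers of F5 are separated by preparative chromatography on a chiral stationary phase (amylose tris(3,5-dimethylphenylcarbamate)); the (4R,5S) enantiomer is 10, where the route is rejoined.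

**Further compounds**

F1 | step 12 | trimethylsilyl dienol ether of 14 | C[Si](C)(C)OC1=C[C@@H]2OC(C)(C)O[C@@H]2C(CO[Si](C)(C)C(C)(C)C)=C1/C=C/CCCCC
F2 | step 12 | ethyl (2E)-4-[(methoxycarbonyl)oxy]-2-methylbut-2-enoate | CCOC(=O)/C(C)=C/COC(=O)OC
F3 | step 3 | racemic cis-fused 3a,7a-dichloro analogue of 6 (dichloro cycloadduct; CH2OTBS carbon unassigned) | C1=C(O[Si](C)(C)C(C)(C)C)C[C@]2(Cl)OC(=O)O[C@]2(Cl)C1CO[Si](C)(C)C(C)(C)C
F4 | step 5 | racemic form of 9 (drawn as the enantiomer that is kept) | C1=C(O[Si](C)(C)C(C)(C)C)C[C@@H]2OC(C)(C)O[C@@H]2[C@@H]1CO[Si](C)(C)C(C)(C)C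
F5 | step 5 | racemic form of 10 (drawn as the enantiomer that is kept) | O=C1C=C(CO[Si](C)(C)C(C)(C)C)[C@H]2OC(C)(C)O[C@H]2C1
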